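Germacrane numbering is used. The 3(2H)-furanone ring (O, C3, C2, C1, C10) that bridges the ten-membered carbocycle C1–C10 is read as a cyclised α′-hydroxy ynone. One operation therefore closes both rings: a palladium/copper thioester–alkyne coupling joins the acyl carbon C1 to the terminal alkyne carbon C2 of an open precursor, and the C10 tertiary hydroxyl then adds across the new ring to C3 of the strained ynone. The precursor is the trans-disubstituted α-methylene-γ-lactone (C6, C7, C11, C12) carrying a (Z)-enyne at C6 and, at C7, the C8–C10 chain that ends in the C1 S-ethyl thioester; a zinc Barbier reaction joins its two halves.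

Key step: step 12

Remarks on the chemistry (assumptions):
- 2-C-Methyl-D-erythrono-1,4-lactone is taken as a commercial carbohydrate building block.
- In step 3, (S,S)-ProPhenol stands for the ligand enantiomer that gives the (4R)-carbinol; if the sense of induction is the opposite, the antipodal ligand is used.

Step 1
Reactants: 1 (2Z)-3-methylpent-2-en-4-yn-1-ol
Product: 3 (2Z)-3-methyl-5-(trimethylsilyl)pent-2-en-4-yn-1-ol, via bis-silylated enynol 2 (not isolated)
Conditions: EtMgBr (2.2 equiv), THF, 0 °C to rt; Me3SiCl (2.3 equiv); then 1 M HCl, rt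
Reagents that add atoms: chlorotrimethylsilane C[Si](C)(C)Cl
Why: Double deprotonation (O–H and alkyne C–H), silylation of both sites and selective acid hydrolysis of the O–Si bond (C-silylation of a terminal alkyne) mask the alkyne for step 3 without touching the Z alkene.

Step 2
Reactants: 3 (2Z)-3-methyl-5-(trimethylsilyl)pent-2-en-4-yn-1-ol
Product: 4 (2Z)-3-methyl-5-(trimethylsilyl)pent-2-en-4-ynal
Conditions: activated MnO2 (10 equiv), CH2Cl2, rt
Reagents that add atoms: none
Why: MnO2 oxidation of the allylic alcohol to the enal is mild enough that the Z geometry should be kept.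

Step 3
Reactants: 4 (2Z)-3-methyl-5-(trimethylsilyl)pent-2-en-4-ynal; 5 methyl prop-2-ynoate (methyl propiolate)
Product: 7 methyl (4R,5Z)-4-hydroxy-6-methyl-8-(trimethylsilyl)oct-5-ene-2,7-diynoate, via methylzinc alkynylide 6 (not isolated)
Conditions: 5 (3 equiv), ZnMe2 (3 equiv), (S,S)-ProPhenol (10 mol%), toluene, 0 to 4 °C; aq. NH4Cl
Reagents that add atoms: none
Why: Zinc-ProPhenol catalytic asymmetric alkynylation adds the propiolate alkynyl group 1,2 to one face of the enal and so sets C6 as R under catalyst control, the silyl cap keeping the substrate alkyne out of the zinc acetylide pool.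

Step 4
Reactants: 7 methyl (4R,5Z)-4-hydroxy-6-methyl-8-(trimethylsilyl)oct-5-ene-2,7-diynoate
Product: 10 (5R)-3-(hydroxymethyl)-5-[(1Z)-2-methyl-4-(trimethylsilyl)but-1-en-3-yn-1-yl]furan-2(5H)-one, via vinylalane 8 (not isolated), via open-chain diol ester 9 (not isolated)
Conditions: iBu2AlH (2.3 equiv), N-methylmorpholine N-oxide (2.3 equiv), THF, 0 °C; paraformaldehyde, 0 °C to rt; aq. potassium sodium tartrate; then PPTS (cat.), CH2Cl2, rt
Reagents that add atoms: formaldehyde C=O (from paraformaldehyde)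
Why: Conjugate syn-hydroalumination of the ynoate (vinylalumination) puts H on C7 and Al on C11, formaldehyde hydroxymethylates C11 with retention, and the cis γ-hydroxy enoate lactonises to the 3-(hydroxymethyl)butenolide with C6 untouched.

Step 5
Reactants: 10 (5R)-3-(hydroxymethyl)-5-[(1Z)-2-methyl-4-(trimethylsilyl)but-1-en-3-yn-1-yl]furan-2(5H)-one
Product: 11 (5R)-3-(hydroxymethyl)-5-[(1Z)-2-methylbut-1-en-3-yn-1-yl]furan-2(5H)-one
Conditions: Bu4NF (1.1 equiv), AcOH (1.2 equiv), THF, 0 °C
Reagents that add atoms: none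
Why: Buffered fluoride protodesilylation frees the terminal alkyne, the acetic acid keeping the medium from deprotonating the acidic C6–H of the butenolide.

Step 6
Reactants: 11 (5R)-3-(hydroxymethyl)-5-[(1Z)-2-methylbut-1-en-3-yn-1-yl]furan-2(5H)-one
Product: 12 (5R)-3-(bromomethyl)-5-[(1Z)-2-methylbut-1-en-3-yn-1-yl]furan-2(5H)-one
Conditions: CBr4, PPh3, CH2Cl2, 0 °C
Reagents that add atoms: carbon tetrabromide BrC(Br)(Br)Br
Why: Appel bromination of the primary allylic alcohol is base-free, so C6 should not racemise.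

Step 7
Reactants: 13 2-C-methyl-D-erythrono-1,4-lactone [(3R,4R)-3,4-dihydroxy-3-methyloxolan-2-one]
Product: 14 (3R,4R)-3-hydroxy-3-methyl-4-[(triethylsilyl)oxy]oxolan-2-one
Conditions: Et3SiCl (1.05 equiv), imidazole, DMF, 0 °C
Reagents that add atoms: chlorotriethylsilane CC[Si](Cl)(CC)CC
Why: Selective silyl ether formation at the secondary C9 hydroxyl over the hindered tertiary C10 hydroxyl; C9 and C10 come with the correct configuration from the sugar lactone.

Step 8
Reactants: 14 (3R,4R)-3-hydroxy-3-methyl-4-[(triethylsilyl)oxy]oxolan-2-one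
Product: 15 S-ethyl (2R,3R)-2,4-dihydroxy-2-methyl-3-[(triethylsilyl)oxy]butanethioate
Conditions: AlMe3 (2.2 equiv), EtSH (2.2 equiv), CH2Cl2, 0 °C to rt; cold aq. potassium sodium tartrate; crude product used at once
Reagents that add atoms: ethanethiol CCS (delivered as dimethylaluminium ethanethiolate CCS[Al](C)C)
Why: Aluminium thiolate acyl substitution opens the lactone, turning C1 into the S-ethyl thioester and freeing the C8 primary alcohol, which is oxidised without delay to forestall relactonisation.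

Step 9
Reactants: 15 S-ethyl (2R,3R)-2,4-dihydroxy-2-methyl-3-[(triethylsilyl)oxy]butanethioate
Product: 16 S-ethyl (2R,3S)-2-hydroxy-2-methyl-4-oxo-3-[(triethylsilyl)oxy]butanethioate
Conditions: Dess–Martin periodinane, NaHCO3, CH2Cl2, 0 °C
Reagents that add atoms: none
Why: Dess–Martin oxidation of the primary alcohol under buffered conditions should give the C8 aldehyde without epimerising C9, the tertiary alcohol and thioester being inert.

Step 10
Reactants: 12 (5R)-3-(bromomethyl)-5-[(1Z)-2-methylbut-1-en-3-yn-1-yl]furan-2(5H)-one; 16 S-ethyl (2R,3S)-2-hydroxy-2-methyl-4-oxo-3-[(triethylsilyl)oxy]butanethioate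
Product: 18 S-ethyl (2R,3R,4R)-2,4-dihydroxy-2-methyl-4-{(2R,3R)-2-[(1Z)-2-methylbut-1-en-3-yn-1-yl]-4-methylidene-5-oxooxolan-3-yl}-3-[(triethylsilyl)oxy]butanethioate, via allylzinc bromide 17 (not isolated)
Conditions: Zn dust, THF/sat. aq. NH4Cl (2:1), 0 °C; product carried on at once
Reagents that add atoms: none
Why: Barbier allylation through a six-membered chair transition state: 17 attacks through ring carbon C7 on the face anti to the C6 side chain (trans-lactone), its ring-fixed E-type γ-substitution gives the 7,8-anti adduct and the Felkin–Anh preference of the α-silyloxy aldehyde points the same way, so the (8R)-alcohol, the C8 epimer of the target, should form and is inverted in step 11.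

Step 11
Reactants: 18 S-ethyl (2R,3R,4R)-2,4-dihydroxy-2-methyl-4-{(2R,3R)-2-[(1Z)-2-methylbut-1-en-3-yn-1-yl]-4-methylidene-5-oxooxolan-3-yl}-3-[(triethylsilyl)oxy]butanethioate; 19 3-methylbutanoic acid (isovaleric acid)
Product: 20 S-ethyl (2R,3R,4S)-2-hydroxy-2-methyl-4-[(3-methylbutanoyl)oxy]-4-{(2R,3S)-2-[(1Z)-2-methylbut-1-en-3-yn-1-yl]-4-methylidene-5-oxooxolan-3-yl}-3-[(triethylsilyl)oxy]butanethioate
Conditions: PPh3, DIAD, toluene, 0 °C to rt
Reagents that add atoms: none
Why: Mitsunobu esterification displaces the C8 alkoxyphosphonium by isovalerate with SN2 inversion and so sets the (8S)-acyloxy centre, the tertiary C10 hydroxyl not being activated.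

Step 12
Reactants: 20 S-ethyl (2R,3R,4S)-2-hydroxy-2-methyl-4-[(3-methylbutanoyl)oxy]-4-{(2R,3S)-2-[(1Z)-2-methylbut-1-en-3-yn-1-yl]-4-methylidene-5-oxooxolan-3-yl}-3-[(triethylsilyl)oxy]butanethioate
Product: 22 9-O-(triethylsilyl)lobatin B, via ten-membered ynone 21 (not isolated)
Conditions: PdCl2(dppf) (10 mol%), P(2-furyl)3 (25 mol%), CuI (1.7 equiv), Et3N, degassed DMF, 50 °C, syringe-pump addition of 20 (final 1 mM)
Reagents that add atoms: none
Why: Zerovalent palladium inserts into the C1–S bond of the thioester (lactone and isovalerate are not activated), the copper acetylide formed at C2 by CuI/Et3N transmetalates, and reductive elimination makes C1–C2, closing the ten-membered carbocycle as the bent ynone 21; the C10 hydroxyl then adds to C3 and C2 is protonated, making O–C3 and the furanone. The closest known reaction types are the palladium/copper coupling of S-ethyl thioesters with terminal alkynes to ynones (acyl Sonogashira type, tolerant of free hydroxyls) and the base- or π-acid-promoted cycloisomerisation of α′-hydroxy ynones to 3(2H)-furanones. The carbocycle closes by macrocyclising reductive elimination at palladium under high dilution, the (Z)-C4=C5 bond and the trans-lactone turning C2 back toward C1; the furanone closes by transannular 5-endo-dig oxa-Michael addition, driven by release of the alkyne bending strain. No stereocentre is created: C10 is carried in from step 7 and the C2=C3 enol ether geometry is fixed by the five-membered ring. The step needs ring closure over oligomerisation (slow addition), attack by O10 only (O9 is silylated, which also blocks 6-endo closure and 8-to-9 acyl migration under Et3N) and an intact α-methylene lactone (CuI in excess precipitates ethanethiolate as CuSEt).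

Step 13
Reactants: 22 9-O-(triethylsilyl)lobatin B
Product: 23 lobatin B
Conditions: HF·pyridine, pyridine, THF, 0 °C to rt
Reagents that add atoms: none
Why: Acidic fluoride desilylation cleaves the secondary triethylsilyl ether without base, so neither 8-to-9 acyl migration nor conjugate addition to the α-methylene lactone is expected.

Compound list
1 | (2Z)-3-methylpent-2-en-4-yn-1-ol | OC/C=C(/C)C#C | starting material
2 | trimethyl{[(2Z)-3-methyl-5-(trimethylsilyl)pent-2-en-4-yn-1-yl]oxy}silane | C[Si](C)(C)OC/C=C(/C)C#C[Si](C)(C)C | intermediate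
3 | (2Z)-3-methyl-5-(trimethylsilyl)pent-2-en-4-yn-1-ol | OC/C=C(/C)C#C[Si](C)(C)C | intermediate
4 | (2Z)-3-methyl-5-(trimethylsilyl)pent-2-en-4-ynal | O=C/C=C(/C)C#C[Si](C)(C)C | intermediate
5 | methyl prop-2-ynoate (methyl propiolate) | C#CC(=O)OC | starting material
6 | methyl(3-methoxy-3-oxoprop-1-yn-1-yl)zinc | C[Zn]C#CC(=O)OC | intermediate
7 | methyl (4R,5Z)-4-hydroxy-6-methyl-8-(trimethylsilyl)oct-5-ene-2,7-diynoate | COC(=O)C#C[C@H](O)/C=C(/C)C#C[Si](C)(C)C | intermediate
8 | methyl (2E,4R,5Z)-2-(diisobutylalumanyl)-4-[(diisobutylalumanyl)oxy]-6-methyl-8-(trimethylsilyl)octa-2,5-dien-7-ynoate (ester and C4 cis) | COC(=O)/C([Al](CC(C)C)CC(C)C)=C\[C@H](O[Al](CC(C)C)CC(C)C)/C=C(/C)C#C[Si](C)(C)C | intermediate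
9 | methyl (2Z,4R,5Z)-4-hydroxy-2-(hydroxymethyl)-6-methyl-8-(trimethylsilyl)octa-2,5-dien-7-ynoate | COC(=O)/C(CO)=C\[C@H](O)/C=C(/C)C#C[Si](C)(C)C | intermediate
10 | (5R)-3-(hydroxymethyl)-5-[(1Z)-2-methyl-4-(trimethylsilyl)but-1-en-3-yn-1-yl]furan-2(5H)-one | OCC1=C[C@@H](/C=C(/C)C#C[Si](C)(C)C)OC1=O | intermediate
11 | (5R)-3-(hydroxymethyl)-5-[(1Z)-2-methylbut-1-en-3-yn-1-yl]furan-2(5H)-one | OCC1=C[C@@H](/C=C(/C)C#C)OC1=O | intermediate
12 | (5R)-3-(bromomethyl)-5-[(1Z)-2-methylbut-1-en-3-yn-1-yl]furan-2(5H)-one | BrCC1=C[C@@H](/C=C(/C)C#C)OC1=O | intermediate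
13 | 2-C-methyl-D-erythrono-1,4-lactone [(3R,4R)-3,4-dihydroxy-3-methyloxolan-2-one] | O=C1[C@](C)(O)[C@H](O)CO1 | starting material
14 | (3R,4R)-3-hydroxy-3-methyl-4-[(triethylsilyl)oxy]oxolan-2-one | O=C1[C@](C)(O)[C@H](O[Si](CC)(CC)CC)CO1 | intermediate
15 | S-ethyl (2R,3R)-2,4-dihydroxy-2-methyl-3-[(triethylsilyl)oxy]butanethioate | CCSC(=O)[C@](C)(O)[C@H](O[Si](CC)(CC)CC)CO | intermediate
16 | S-ethyl (2R,3S)-2-hydroxy-2-methyl-4-oxo-3-[(triethylsilyl)oxy]butanethioate | CCSC(=O)[C@](C)(O)[C@H](O[Si](CC)(CC)CC)C=O | intermediate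
17 | bromo{[(5R)-5-[(1Z)-2-methylbut-1-en-3-yn-1-yl]-2-oxo-2,5-dihydrofuran-3-yl]methyl}zinc | Br[Zn]CC1=C[C@@H](/C=C(/C)C#C)OC1=O | intermediate
18 | S-ethyl (2R,3R,4R)-2,4-dihydroxy-2-methyl-4-{(2R,3R)-2-[(1Z)-2-methylbut-1-en-3-yn-1-yl]-4-methylidene-5-oxooxolan-3-yl}-3-[(triethylsilyl)oxy]butanethioate (trans-lactone, C8 epimeric to the target) | CCSC(=O)[C@](C)(O)[C@H](O[Si](CC)(CC)CC)[C@H](O)[C@H]1C(=C)C(=O)O[C@@H]1/C=C(/C)C#C | intermediate
19 | 3-methylbutanoic acid (isovaleric acid) | CC(C)CC(=O)O | starting material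
20 | S-ethyl (2R,3R,4S)-2-hydroxy-2-methyl-4-[(3-methylbutanoyl)oxy]-4-{(2R,3S)-2-[(1Z)-2-methylbut-1-en-3-yn-1-yl]-4-methylidene-5-oxooxolan-3-yl}-3-[(triethylsilyl)oxy]butanethioate | CCSC(=O)[C@](C)(O)[C@H](O[Si](CC)(CC)CC)[C@@H](OC(=O)CC(C)C)[C@H]1C(=C)C(=O)O[C@@H]1/C=C(/C)C#C | intermediate
21 | (4Z,6R,7S,8S,9R,10R)-10-hydroxy-8-(3-methylbutanoyloxy)-1-oxo-9-(triethylsilyloxy)germacra-4,11(13)-dien-2-yn-12,6-olide (ten-membered ynone) | C=C1C(=O)O[C@@H]2/C=C(/C)C#CC(=O)[C@](C)(O)[C@H](O[Si](CC)(CC)CC)[C@@H](OC(=O)CC(C)C)[C@@H]12 | intermediate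
22 | 9-O-(triethylsilyl)lobatin B | C=C1C(=O)O[C@@H]2/C=C(/C)C3=CC(=O)[C@](C)(O3)[C@H](O[Si](CC)(CC)CC)[C@@H](OC(=O)CC(C)C)[C@@H]12 | intermediate
23 | lobatin B | C=C1C(=O)O[C@@H]2/C=C(/C)C3=CC(=O)[C@](C)(O3)[C@H](O)[C@@H](OC(=O)CC(C)C)[C@@H]12 | target

Total step count: 13. Longest linear sequence: 10 steps (steps 1–6 and 10–13, from compound 1); the second branch (steps 7–9, from compound 13) joins at step 10.

Steps most likely to fail

Step 12 (key step). The ring closure at palladium may lose to intermolecular coupling and alkyne homocoupling, because the ten-membered ring must hold a bent C1–C2≡C3–C4 unit; zerovalent palladium may also ionise the allylic C6–O bond of the lactone. A slow oxa-Michael step alone would be cured by adding AuCl(PPh3)/AgOTf to the flask and is not the main concern. The fallback sets out from 20 and returns at 22, and closes the ring without an alkyne in it. Markovnikov hydration of the terminal alkyne (Au(NTf2)(PPh3) 5 mol%, wet 1,4-dioxane, rt) should give the (Z)-enone methyl ketone F1. Soft enolisation of its methyl ketone (MgBr2·OEt2, iPr2NEt, CH2Cl2, slow addition, rt) and intramolecular Claisen acylation by the magnesium-chelated α-hydroxy thioester should give the ten-membered 1,3-diketone F2. PPTS in benzene at 50 °C then adds the C10 hydroxyl to the C3 ketone and dehydrates to the furanone 22.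

Step 11. The hindered C8 hydroxyl may be activated slowly, so that elimination toward C7, or attack of the thioester carbonyl oxygen on C8 with loss of the thioester, overtakes displacement by the weakly acidic isovaleric acid. The fallback sets out from 18 and returns at 20, and separates activation from displacement. Tf2O and pyridine in CH2Cl2 at −30 °C should convert the secondary hydroxyl into the C8 triflate F3. Caesium 3-methylbutanoate (CsO2CCH2CHMe2) with 18-crown-6 in toluene at rt then displaces it with inversion to give 20.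

Step 4. The aluminium hydride may over-reduce the ester, the aluminium allenolate may lose the cis geometry, or formaldehyde capture may be sluggish. The fallback sets out from 7 and returns at 10, and builds the C11 substituent by cross-coupling. Syn-hydrostannation with Bu3SnH and Pd(PPh3)4 (THF, 0 °C) places tin on C11, and the cis γ-hydroxy ester lactonises to the 3-(tributylstannyl)butenolide F4. Iodine in CH2Cl2 at 0 °C should give the 3-iodobutenolide F5. Stille coupling of F5 with (tributylstannyl)methanol (Pd(PPh3)4, 1,4-dioxane, 80 °C) gives 10.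

Further compounds
F1 | step 12 | S-ethyl (2R,3R,4S)-2-hydroxy-2-methyl-4-[(3-methylbutanoyl)oxy]-4-{(2R,3S)-4-methylidene-2-[(1Z)-2-methyl-3-oxobut-1-en-1-yl]-5-oxooxolan-3-yl}-3-[(triethylsilyl)oxy]butanethioate | CCSC(=O)[C@](C)(O)[C@H](O[Si](CC)(CC)CC)[C@@H](OC(=O)CC(C)C)[C@H]1C(=C)C(=O)O[C@@H]1/C=C(/C)C(C)=O
F2 | step 12 | (4Z,6R,7S,8S,9R,10R)-10-hydroxy-8-(3-methylbutanoyloxy)-1,3-dioxo-9-(triethylsilyloxy)germacra-4,11(13)-dien-12,6-olide | C=C1C(=O)O[C@@H]2/C=C(/C)C(=O)CC(=O)[C@](C)(O)[C@H](O[Si](CC)(CC)CC)[C@@H](OC(=O)CC(C)C)[C@@H]12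
F3 | step 11 | S-ethyl (2R,3R,4R)-2-hydroxy-2-methyl-4-{(2R,3S)-2-[(1Z)-2-methylbut-1-en-3-yn-1-yl]-4-methylidene-5-oxooxolan-3-yl}-3-[(triethylsilyl)oxy]-4-[(trifluoromethanesulfonyl)oxy]butanethioate (same spatial arrangement as 18) | CCSC(=O)[C@](C)(O)[C@H](O[Si](CC)(CC)CC)[C@H](OS(=O)(=O)C(F)(F)F)[C@H]1C(=C)C(=O)O[C@@H]1/C=C(/C)C#C
F4 | step 4 | (5R)-5-[(1Z)-2-methyl-4-(trimethylsilyl)but-1-en-3-yn-1-yl]-3-(tributylstannyl)furan-2(5H)-one | CCCC[Sn](CCCC)(CCCC)C1=C[C@@H](/C=C(/C)C#C[Si](C)(C)C)OC1=O
F5 | step 4 | (5R)-3-iodo-5-[(1Z)-2-methyl-4-(trimethylsilyl)but-1-en-3-yn-1-yl]furan-2(5H)-one | IC1=C[C@@H](/C=C(/C)C#C[Si](C)(C)C)OC1=O
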